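The data were computed from invented constants, and the scatter is random.

Late in the runs, after the first hour, the solid substrate falls steadily while product rises. The flask holds solid substrate, part of it dissolved as starting material, with partner, free catalyst and added ligand.

| flask | solid substrate | partner | free catalyst | added ligand | remark | time |
|---|---|---|---|---|---|---|
| Thursday's | 0.50 M | 0.53 M | 1 mM | 0.72 mM | run made earlier |  |
| Friday's | 0.50 M | 0.57 M | 1 mM | 0.72 mM | run made earlier |  |
| Tuesday's | 0.50 M | 0.55 M | 1 mM | 0.72 mM | run made earlier |  |
| noon | 0.50 M | 0.470 M | 1.0 mM | 0.72 mM |  | 15 h |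
| spring | 0.50 M | 0.710 M | 1.0 mM | 0.72 mM |  | 15 h |

| run | time / h | solid substrate / % | product / % |
|---|---|---|---|
| Thursday's | 1.00 | 88.9 | 0.4 |
| Thursday's | 2.50 | 87.3 | 1.6 |
| Thursday's | 5.00 | 84.8 | 3.3 |
| Thursday's | 8.00 | 81.5 | 6.5 |
| Friday's | 1.00 | 88.0 | 0.8 |
| Friday's | 2.50 | 86.7 | 1.1 |
| Friday's | 5.00 | 84.5 | 3.7 |
| Friday's | 8.00 | 81.0 | 6.3 |
| Tuesday's | 2.00 | 87.2 | 0.9 |
| Tuesday's | 4.00 | 86.7 | 3.7 |
| Tuesday's | 6.00 | 83.7 | 4.9 |
| Tuesday's | 8.00 | 81.6 | 6.4 |

(standard deviation of a reading: 0.5 percentage points)

- amounts and yields of by-product count idle adduct too
- given per volume of solution although it is solid: solid substrate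
- reactions considered so far: catalyst intermediate C -> free catalyst + product; catalyst intermediate A <-> by-product + catalyst intermediate B; partner + free catalyst <-> catalyst intermediate A; free catalyst + added ligand <-> idle complex; starting material + catalyst intermediate B <-> catalyst intermediate C; starting material + by-product <-> idle adduct; solid substrate <-> starting material
- at the start none of the solid substrate is in solution
- what has only dissolved of solid substrate counts as not reacted
- apart from what has only dissolved, what has gone from solid substrate into another species counts as reacted, even if it can come back

1. part of the solid substrate that has reacted (what has only dissolved counts as not reacted) at the end, noon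
2. part of the solid substrate that has reacted (what has only dissolved counts as not reacted) at the end, spring
3. what raising the concentration of partner from its lowest to its highest value here does to the part of the solid substrate that has reacted (what has only dissolved counts as not reacted) (changes below 5 percentage points count as none) (it rises / no change / it falls)

Two numbers seem not to go together: at 8.00 h in Thursday's run 18.5 % of the solid substrate had gone, yet product stood at 6.5 %. The first hour shows where the gap begins. By 1.00 h that run had lost 11.1 % of its solid substrate, with product at 0.4 %. I read this first drop as dissolving, which counts as not reacted, and the later fall as reaction.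

From first to last reading, the three runs together lost 20 percentage points of solid substrate in 20.0 h, and this loss per hour, times c(solid substrate) over c(free catalyst), made 5.00 h⁻¹. This is the turnover frequency, the solid substrate reacted per hour for each free catalyst charged. Multiplied by c(free catalyst) and time and divided by c(solid substrate), it gave me 15.0 % for noon and for spring. At 8.00 h the solid substrate stood at 81.5 %, 81.6 % and 81.0 % for c(partner) of 0.53 M, 0.55 M and 0.57 M, so I expected no change, though noon and spring lie outside that span.

The forecast, somewhat above mine, gave 15.8 % for the noon flask, 18 % for the spring flask and no change between them, holding that “the rate is steady and set by the catalyst”.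

The noon flask gave 14.1 % and the spring flask 15.0 %, a change of 0.97 points, which is less than 5 points: no change.

    catalyst intermediate C → free catalyst + product (k = 190 h⁻¹)
    catalyst intermediate A ⇌ by-product + catalyst intermediate B (K = 4.20 M, k = 150 h⁻¹)
    partner + free catalyst ⇌ catalyst intermediate A (K = 5.70 L mol⁻¹, k = 85.0 L mol⁻¹ h⁻¹)
    free catalyst + added ligand ⇌ idle complex (K = 1800 L mol⁻¹, k = 300 L mol⁻¹ h⁻¹)
    starting material + catalyst intermediate B ⇌ catalyst intermediate C (K = 0.690 L mol⁻¹, k = 320 L mol⁻¹ h⁻¹)
    starting material + by-product ⇌ idle adduct, settled at all times (K = 6.70 L mol⁻¹)
    solid substrate ⇌ starting material, rate k7*(cs7 - [starting material]) while solid is left; crystals form when [starting material] > cs7 (solubility = 0.0540 M, k = 5.30 h⁻¹)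

For the noon flask, 5.00 h⁻¹ had given 15.0 % against the 14.1 % found. I then took the neighbouring flask, like noon but with 6.0 × 10⁻⁴ M of free catalyst. The same turnover frequency gave 9.00 % for it. That flask gave 8.51 % reacted, with 10.7 % starting material in solution and 93 % of its partner still unbound at 15.0 h.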